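**Strategy.** Ring D is disconnected at C8–C15 and C15–C16. C15 is the one ring D carbon that bears only hydrogen, and it sits between the fully substituted C8 and C16 (which carries the C17 methyl), so it can be delivered as a single carbene carbon. In one operation the C13 acetyl group of a cis-fused perhydrofluorene becomes an alkylidene carbene that inserts into the tertiary C8–H bond, closing ring D (C8, C14, C13, C16, C15) and making C8 quaternary with retention. The precursor is the 3-O-TBS trimethyl ester 23, with rings A to C and all stereocentres set and the acetyl group cis to H8. An asymmetric Michael addition fixes C10; every other centre follows from it.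

Key step: step 16

Remarks. Gibberellane numbering is used: ring A = C1–C5, C10; ring B = C5, C6, C8, C9, C10; ring C = C8, C9, C11–C14; ring D = C8, C14, C13, C16, C15; C7 on C6, C18 and C19 on C4, C20 on C10, C17 on C16. β is the face of H5 and H9 in 30; α is the face of C19 and C20. Acid 1 is assumed to be a catalogue compound.

Step 1
Reactants: 1 (2-bromo-5-chlorophenyl)acetic acid; 2 Meldrum's acid
Product: 4 methyl 4-(2-bromo-5-chlorophenyl)-3-oxobutanoate, via acyl Meldrum's acid 3 (not isolated)
Conditions: DCC, DMAP, CH2Cl2, 0 °C to rt; filter; MeOH, reflux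
Reagents that add atoms: methanol, SMILES CO
Why: Carbodiimide-mediated C-acylation of Meldrum's acid followed by alcoholysis with loss of acetone and CO2 is the standard homologation of a carboxylic acid to its β-keto ester, and no stereocentre is formed.

Step 2
Reactants: 4 methyl 4-(2-bromo-5-chlorophenyl)-3-oxobutanoate
Product: 5 methyl 5-chloro-2-oxoindane-1-carboxylate (racemic and largely enolised)
Conditions: NaH, Pd(PPh3)4 (cat.), DMF, 110 °C; then aq. HCl
Reagents that add atoms: none
Why: Intramolecular arylation of the soft β-keto ester enolate by zerovalent palladium (oxidative addition at C–Br and not at C–Cl, then C–C reductive elimination from a six-membered palladacycle) closes ring B as a 2-indanone and leaves chlorine para to the new C9–C10 bond, that is at C13.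

Step 3
Reactants: 5 methyl 5-chloro-2-oxoindane-1-carboxylate; 6 acrolein
Product: 7 (1R)-1-(3-oxopropyl) indanone ester
Conditions: 9-O-(9-phenanthryl)cupreidine or 9-O-(9-phenanthryl)cupreine (10 mol%, pseudo-enantiomer chosen for the C10 configuration of 7), CH2Cl2, −25 °C
Reagents that add atoms: none
Why: Bifunctional cinchona-base catalysis of the Michael addition of an α-substituted β-keto ester to an enal (the quinuclidine deprotonates the enol and the 6'-OH binds acrolein) should create the quaternary C10 centre under catalyst control, and one calibration run settles which pseudo-enantiomer is used.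

Step 4
Reactants: 7 (1R)-1-(3-oxopropyl) indanone ester; 8 methyl diazoacetate
Product: 9 side-chain β-keto ester
Conditions: SnCl2 (10 mol%), CH2Cl2, rt
Reagents that add atoms: none
Why: In the Roskamp reaction the diazo ester adds to the aldehyde under SnCl2 catalysis and a 1,2-hydride shift with loss of N2 gives the β-keto ester chemoselectively, leaving the ring ketone and C10 untouched.

Step 5
Reactants: 9 side-chain β-keto ester
Product: 10 tricyclic enone diester
Conditions: piperidine, AcOH (cat.), toluene, reflux, Dean–Stark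
Reagents that add atoms: none
Why: Intramolecular Knoevenagel condensation of the active C4 methylene with the C5 ketone closes the six-membered ring A irreversibly by loss of water (the second half of a Robinson-type annulation) without touching C10.

Step 6
Reactants: 10 tricyclic enone diester
Product: 11 C4-methylated indene keto diester
Conditions: Cs2CO3, MeI, DMF, 0 °C to rt
Reagents that add atoms: iodomethane, SMILES CI
Why: Deprotonation at the benzylic γ-carbon C6 gives an extended enolate that should be C-alkylated at C4 between ketone and ester (the regiochemistry of Hagemann-ester alkylation), with MeI entering on the β face anti to the pseudo-axial C20 ester on C10, so that C18 is β and the C19 ester is cis to C20.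

Step 7
Reactants: 11 C4-methylated indene keto diester
Product: 12 keto aldehyde with trans-fused rings A and B
Conditions: Rh(acac)(CO)2 (cat.), P(O-2,4-t-Bu2C6H3)3, CO/H2 (1:1, 40 bar), toluene, 90 °C
Reagents that add atoms: carbon monoxide, SMILES [C-]#[O+]
Why: Rhodium-catalysed hydroformylation adds H and CHO syn across the styrene-type C5=C6 bond, with the metal and hence the formyl group at the less hindered benzylic C6 and delivery from the β face opposite the two α esters on C4 and C10, which should set H5 β (trans A/B fusion) and place C7 on the β face of C6.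

Step 8
Reactants: 12 keto aldehyde
Product: 13 diol with axial 3β-hydroxyl
Conditions: LiBH(s-Bu)3, THF, −78 °C; aq. NH4Cl
Reagents that add atoms: none
Why: The bulky trialkylborohydride reduces the aldehyde and attacks the C3 ketone of the chair-shaped ring A along the equatorial trajectory, as in 4,4-disubstituted 3-keto terpenoids, which should give the axial 3β-alcohol cis to C18 while the esters stay inert at −78 °C.

Step 9
Reactants: 13 diol
Product: 14 bis-TBS ether
Conditions: TBSOTf, 2,6-lutidine, CH2Cl2, 0 °C
Reagents that add atoms: tert-butyldimethylsilyl trifluoromethanesulfonate, SMILES CC(C)(C)[Si](C)(C)OS(=O)(=O)C(F)(F)F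
Why: A silyl triflate with a hindered pyridine base silylates both the primary and the hindered axial secondary hydroxyl (standard silyl ether formation).

Step 10
Reactants: 14 bis-TBS ether
Product: 15 3-O-TBS primary alcohol
Conditions: camphorsulfonic acid (cat.), MeOH/CH2Cl2, 0 °C
Reagents that add atoms: none
Why: Acid-catalysed methanolysis removes a primary TBS ether far faster than the hindered neopentyl-type secondary one, which frees the C7 hydroxyl that is needed to steer step 12.

Step 11
Reactants: 15 3-O-TBS primary alcohol; 16 tributyl(1-ethoxyvinyl)stannane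
Product: 18 C13 acetyl arene, via aryl enol ether 17 (not isolated)
Conditions: Pd2(dba)3 (cat.), P(t-Bu)3, CsF, dioxane, 100 °C; then 0.5 M HCl, THF, 0 °C
Reagents that add atoms: water, SMILES O
Why: Stille coupling of the aryl chloride under bulky trialkylphosphine and fluoride activation installs a 1-ethoxyvinyl group that mild acid hydrolyses to the C13 acetyl group (C16 and C17) while the hindered silyl ether survives.

Step 12
Reactants: 18 C13 acetyl arene
Product: 19 cis-fused perhydrofluorene diol
Conditions: H2 (70 bar), Rh/Al2O3 (5 wt%), i-PrOH, 50 °C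
Reagents that add atoms: none
Why: Heterogeneous rhodium saturates the arene by all-cis delivery of hydrogen from the β face, which the α C20 ester on C10 leaves open and to which the C7 hydroxymethyl group anchors the substrate (haptophilic effect), so H8 and H9 should be β (cis B/C fusion) and H13 β, the aryl ketone being reduced to the carbinol on the way.

Step 13
Reactants: 19 cis-fused perhydrofluorene diol
Product: 20 keto acid (13-epi)
Conditions: Pr4N[RuO4] (cat.), N-methylmorpholine N-oxide monohydrate, MeCN, rt
Reagents that add atoms: water, SMILES O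
Why: Perruthenate-catalysed oxidation with the N-oxide in the presence of water takes the primary alcohol through the aldehyde hydrate to the acid and the secondary carbinol to the methyl ketone, with silyl ether and esters unaffected.

Step 14
Reactants: 20 keto acid (13-epi); 21 trimethylsilyldiazomethane
Product: 22 13-epi keto triester
Conditions: MeOH/toluene, 0 °C
Reagents that add atoms: none
Why: Esterification through the methyldiazonium ion that forms from the silyl diazomethane in methanol is selective for the carboxylic acid, since the ketone does not react without a Lewis acid.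

Step 15
Reactants: 22 13-epi keto triester
Product: 23 keto triester precursor
Conditions: NaOMe (cat.), MeOH, 40 °C
Reagents that add atoms: none
Why: Reversible enolisation should equilibrate C13 to the epimer whose acetyl group is equatorial in the ring C chair that keeps the quaternary C10 equatorial, that is acetyl cis to H8 and H9, while C6 stays in its more stable form (C7 trans to C4 and C14) and methoxide cannot scramble methyl esters.

Step 16
Reactants: 23 keto triester precursor; 21 trimethylsilyldiazomethane
Product: 26 tetracyclic C15,C16-alkene, via diazoalkene 24 (not isolated), via alkylidene carbene 25 (not isolated)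
Conditions: n-BuLi, THF, −78 °C (21 to LiC(N2)SiMe3); add 23; −78 °C to rt; aq. NH4Cl
Reagents that add atoms: none
Why: Lithiated 21 adds to the C16 carbonyl and the β-silyl alkoxide collapses with loss of Me3SiOLi (Peterson-type olefination) to diazoalkene 24, which sheds N2 to give alkylidene carbene 25. The singlet carbene inserts in a concerted three-centre manner into the C8–H bond five atoms away, the known 1,5 C–H insertion of alkylidene carbenes that converts dialkyl ketones into cyclopentenes. Ring D is closed by this insertion as a five-membered bridge across the 1,3-positions C13 and C8 of ring C, which requires the chair in which the carbene-bearing carbon and H8 are both axial, and the cis B/C fusion makes that chair reachable at the cost of an axial C10. C8 becomes quaternary with retention, so its configuration is dictated by the cis H8/H9 fusion from step 12 and the cis acetyl/H8 relation from step 15. The step needs site selectivity between the two 1,3-diaxial candidates C8–H and C11–H and must outrun the 1,2-methyl shift to an alkyne: a methine C–H is intrinsically several times more reactive than a methylene, and dialkyl alkylidene carbenes insert faster than they rearrange. The esters and the silyl ether are spectators at −78 °C, and enolisation at C13 is harmless because 23 is already the thermodynamic epimer.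

Step 17
Reactants: 26 tetracyclic C15,C16-alkene
Product: 28 C16 tertiary alcohol, via C16 hydroperoxide 27 (not isolated)
Conditions: Mn(dpm)3 (cat.), PhSiH3, O2 (1 atm), i-PrOH/CH2Cl2, 0 °C; then P(OEt)3
Reagents that add atoms: dioxygen, SMILES O=O
Why: In the Mukaiyama hydration a manganese hydride transfers a hydrogen atom to C15, the tertiary C16 radical is captured by O2 on the exo face of the bicyclo[3.2.1]octane (the side of the C14 bridge, away from the C9–C11–C12 bridge), and phosphite reduction of the hydroperoxide should give the alcohol with exo hydroxyl and endo methyl.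

Step 18
Reactants: 28 C16 tertiary alcohol
Product: 29 3-O-TBS tricarboxylic acid
Conditions: n-PrSLi (from n-PrSH, n-BuLi), HMPA, rt; then 1 M HCl
Reagents that add atoms: none
Why: SN2 dealkylation by thiolate attacks the unhindered O-methyl carbons, so the neopentyl-type C19 and C20 esters and the C7 ester are cleaved alike without touching C6 or the tertiary alcohol, and the silyl ether still blocks retro-aldol opening of the C3–C4 bond.

Step 19
Reactants: 29 3-O-TBS tricarboxylic acid
Product: 30 target tricarboxylic acid
Conditions: Bu4NF, THF, 50 °C; then dilute HCl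
Reagents that add atoms: none
Why: Fluoride cleavage of the silyl ether under non-acidic conditions frees the 3β-hydroxyl without cationic rearrangement at the tertiary C16 carbinol, and the C19 carboxylate is too poor an acceptor for retro-aldol epimerisation at C3.

**Compound list**

1 | (2-bromo-5-chlorophenyl)acetic acid | OC(=O)Cc1cc(Cl)ccc1Br | starting material
2 | Meldrum's acid (2,2-dimethyl-1,3-dioxane-4,6-dione) | CC1(C)OC(=O)CC(=O)O1 | starting material
3 | acyl Meldrum's acid, enol form | CC1(C)OC(=O)C(=C(O)Cc2cc(Cl)ccc2Br)C(=O)O1 | intermediate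
4 | methyl 4-(2-bromo-5-chlorophenyl)-3-oxobutanoate | COC(=O)CC(=O)Cc1cc(Cl)ccc1Br | intermediate
5 | methyl 5-chloro-2-oxo-2,3-dihydro-1H-indene-1-carboxylate (racemic, mainly enol; indane C1 = C10, C2 = C5, C3 = C6, C5 = C13) | COC(=O)C1C(=O)Cc2cc(Cl)ccc21 | intermediate
6 | acrolein | C=CC=O | starting material
7 | methyl (1R)-5-chloro-2-oxo-1-(3-oxopropyl)-2,3-dihydro-1H-indene-1-carboxylate | O=C1Cc2cc(Cl)ccc2[C@]1(C(=O)OC)CCC=O | intermediate
8 | methyl diazoacetate | COC(=O)C=[N+]=[N-] | starting material
9 | methyl 5-[(1R)-5-chloro-1-(methoxycarbonyl)-2-oxo-2,3-dihydro-1H-inden-1-yl]-3-oxopentanoate | O=C1Cc2cc(Cl)ccc2[C@]1(C(=O)OC)CCC(=O)CC(=O)OC | intermediate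
10 | dimethyl 7-chloro-2-oxo-2,3,4,9-tetrahydro-4aH-fluorene-1,4a-dicarboxylate, C10 as in 7 (C3 ketone, C4=C5, C6 methylene, ring C arene) | COC(=O)C1=C2Cc3cc(Cl)ccc3[C@]2(C(=O)OC)CCC1=O | intermediate
11 | dimethyl 7-chloro-1-methyl-2-oxo-1,2,3,4-tetrahydro-4aH-fluorene-1,4a-dicarboxylate with cis esters (C18 β, C19 and C20 α, C5=C6) | C[C@]1(C(=O)OC)C2=Cc3cc(Cl)ccc3[C@]2(C(=O)OC)CCC1=O | intermediate
12 | keto aldehyde: 11 with H5 β and formyl (C7) on the β face of C6, trans-fused rings A and B | C[C@]1(C(=O)OC)[C@H]2[C@H](C=O)c3cc(Cl)ccc3[C@]2(C(=O)OC)CCC1=O | intermediate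
13 | diol: axial 3β-hydroxyl, C7 hydroxymethyl, C19 and C20 methyl esters, 13-chloro arene | C[C@]1(C(=O)OC)[C@H]2[C@H](CO)c3cc(Cl)ccc3[C@]2(C(=O)OC)CC[C@@H]1O | intermediate
14 | bis-TBS ether of 13 | C[C@]1(C(=O)OC)[C@H]2[C@H](CO[Si](C)(C)C(C)(C)C)c3cc(Cl)ccc3[C@]2(C(=O)OC)CC[C@@H]1O[Si](C)(C)C(C)(C)C | intermediate
15 | 3-O-TBS ether with free C7 hydroxyl | C[C@]1(C(=O)OC)[C@H]2[C@H](CO)c3cc(Cl)ccc3[C@]2(C(=O)OC)CC[C@@H]1O[Si](C)(C)C(C)(C)C | intermediate
16 | tributyl(1-ethoxyvinyl)stannane | CCCC[Sn](CCCC)(CCCC)C(=C)OCC | starting material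
17 | 13-(1-ethoxyvinyl) arene | C[C@]1(C(=O)OC)[C@H]2[C@H](CO)c3cc(C(=C)OCC)ccc3[C@]2(C(=O)OC)CC[C@@H]1O[Si](C)(C)C(C)(C)C | intermediate
18 | 13-acetyl arene (C16, C17 in place) | C[C@]1(C(=O)OC)[C@H]2[C@H](CO)c3cc(C(C)=O)ccc3[C@]2(C(=O)OC)CC[C@@H]1O[Si](C)(C)C(C)(C)C | intermediate
19 | perhydrofluorene diol: H8, H9 and H13 all β (mutually cis), C7 hydroxymethyl, 1-hydroxyethyl at C13 (both carbinol epimers) | C[C@]1(C(=O)OC)[C@H]2[C@H](CO)[C@H]3C[C@@H](C(C)O)CC[C@H]3[C@]2(C(=O)OC)CC[C@@H]1O[Si](C)(C)C(C)(C)C | intermediate
20 | keto acid: C7 carboxylic acid, acetyl at C13 trans to H8 (13-epi) | C[C@]1(C(=O)OC)[C@H]2[C@H](C(=O)O)[C@H]3C[C@@H](C(C)=O)CC[C@H]3[C@]2(C(=O)OC)CC[C@@H]1O[Si](C)(C)C(C)(C)C | intermediate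
21 | trimethylsilyldiazomethane | C[Si](C)(C)C=[N+]=[N-] | starting material
22 | 13-epi keto triester | C[C@]1(C(=O)OC)[C@H]2[C@H](C(=O)OC)[C@H]3C[C@@H](C(C)=O)CC[C@H]3[C@]2(C(=O)OC)CC[C@@H]1O[Si](C)(C)C(C)(C)C | intermediate
23 | keto triester precursor: cis-fused perhydrofluorene, H8 and H9 cis, acetyl at C13 cis to H8, 3β-OTBS, trimethyl ester | C[C@]1(C(=O)OC)[C@H]2[C@H](C(=O)OC)[C@H]3C[C@H](C(C)=O)CC[C@H]3[C@]2(C(=O)OC)CC[C@@H]1O[Si](C)(C)C(C)(C)C | intermediate
24 | diazoalkene from 23 | C[C@]1(C(=O)OC)[C@H]2[C@H](C(=O)OC)[C@H]3C[C@H](C(C)=C=[N+]=[N-])CC[C@H]3[C@]2(C(=O)OC)CC[C@@H]1O[Si](C)(C)C(C)(C)C | intermediate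
25 | alkylidene carbene (C16=C15:) | C[C@]1(C(=O)OC)[C@H]2[C@H](C(=O)OC)[C@H]3C[C@H](C(C)=[C])CC[C@H]3[C@]2(C(=O)OC)CC[C@@H]1O[Si](C)(C)C(C)(C)C | intermediate
26 | tetracyclic C15,C16-alkene: gibberellane skeleton, 16-methyl cyclopentene ring D, 3β-OTBS, trimethyl ester | C[C@]1(C(=O)OC)[C@H]2[C@H](C(=O)OC)[C@@]34C[C@@H](CC[C@H]3[C@]2(C(=O)OC)CC[C@@H]1O[Si](C)(C)C(C)(C)C)C(C)=C4 | intermediate
27 | C16 exo-hydroperoxide | C[C@]1(C(=O)OC)[C@H]2[C@H](C(=O)OC)[C@@]34C[C@@H](CC[C@H]3[C@]2(C(=O)OC)CC[C@@H]1O[Si](C)(C)C(C)(C)C)[C@](C)(OO)C4 | intermediate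
28 | C16 tertiary alcohol (exo hydroxyl, endo methyl), 3β-OTBS, trimethyl ester | C[C@]1(C(=O)OC)[C@H]2[C@H](C(=O)OC)[C@@]34C[C@@H](CC[C@H]3[C@]2(C(=O)OC)CC[C@@H]1O[Si](C)(C)C(C)(C)C)[C@](C)(O)C4 | intermediate
29 | 3-O-TBS tricarboxylic acid | C[C@]1(C(=O)O)[C@H]2[C@H](C(=O)O)[C@@]34C[C@@H](CC[C@H]3[C@]2(C(=O)O)CC[C@@H]1O[Si](C)(C)C(C)(C)C)[C@](C)(O)C4 | intermediate
30 | CNP0183110.3: 3β,16-dihydroxy-16-methyl gibberellane-7,19,20-trioic acid (16-hydroxyl exo) | C[C@]1(C(=O)O)[C@H]2[C@H](C(=O)O)[C@@]34C[C@@H](CC[C@H]3[C@]2(C(=O)O)CC[C@@H]1O)[C@](C)(O)C4 | target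

Total step count: 19. Longest linear sequence: 19 steps (1 to 30).

**Steps most likely to fail**

Step 16. The carbene is formed mainly in the ring C chair that carries the alkylidene group equatorially, so capture by solvent, insertion into the C11–H bond or 1,2-methyl shift to an alkyne may win before the ring flips. The fallback sets out from 23 and rejoins the route at 28, using a metal carbenoid that survives until the diaxial geometry is reached. Kinetic enolisation of the methyl ketone with LiN(SiMe3)2 and acylation with 2,2,2-trifluoroethyl trifluoroacetate gives the trifluoroacetyl diketone F1. MsN3 and Et3N in wet MeCN convert it by detrifluoroacetylative diazo transfer into the α-diazo ketone F2. Rh2(OAc)4 in CH2Cl2 then effects the established 1,5 C–H insertion of a rhodium carbenoid into the tertiary C8–H bond to give the ring D cyclopentanone F3 (C16 ketone, the former methyl carbon now C15). Wittig methylenation with Ph3P=CH2 restores the missing carbon as the 16-methylene compound F4. Mukaiyama hydration of F4 under the conditions of step 17 places the hydroxyl exo and gives 28.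

Step 7. The hindered trisubstituted alkene may insert slowly into the rhodium hydride, and plain hydrogenation of the C5=C6 bond may compete, which loses C7. The fallback sets out from 11 and rejoins at 13 by stoichiometric hydroboration and one-carbon homologation. Ethylene glycol and TsOH (toluene, Dean–Stark) protect the C3 ketone as the dioxolane F5. BH3·SMe2 adds from the β face with boron at C6, as for 4,4-dimethyl-5-ene steroids, and treatment with pinacol gives the C6 pinacol boronate F6. Matteson homologation with ClCH2Li (from BrCH2Cl and n-BuLi, −78 °C) followed by NaOH/H2O2 gives the ketal alcohol F7 with retention at C6. Aqueous HCl in THF releases the keto alcohol F8, and LiBH(s-Bu)3 as in step 8 gives 13.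

Step 12. Facial selectivity may be poor if the hydroxymethyl group fails to anchor the arene on the β face, so that hydrogen arrives from the α face. The fallback sets out from 18 and rejoins at 23; it puts both benzylic substituents on the α face before hydrogenation and corrects C6 afterwards. Oxidation with Pr4N[RuO4] and N-methylmorpholine N-oxide monohydrate gives the C7 acid F9, and 21 in MeOH gives the methyl ester F10. LiN(i-Pr)2 (2.2 equiv, −78 °C) forms the C6 ester enolate together with the acetyl enolate. Kinetic protonation with 2,6-di-tert-butylphenol from the β face, anti to C4, gives the 6-epi ester F11 with C7 α. Hydrogenation over Rh/Al2O3 is then directed to the β face by the C7 and C20 esters and gives the perhydro carbinol F12. Dess–Martin periodinane gives the 6,13-bis-epi ketone F13, and NaOMe in MeOH equilibrates C6 and C13 together to 23.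

Further compounds
F1 | step 16 | trifluoroacetyl diketone from 23 | C[C@]1(C(=O)OC)[C@H]2[C@H](C(=O)OC)[C@H]3C[C@H](C(=O)CC(=O)C(F)(F)F)CC[C@H]3[C@]2(C(=O)OC)CC[C@@H]1O[Si](C)(C)C(C)(C)C
F2 | step 16 | α-diazo ketone at C13 | C[C@]1(C(=O)OC)[C@H]2[C@H](C(=O)OC)[C@H]3C[C@H](C(=O)C=[N+]=[N-])CC[C@H]3[C@]2(C(=O)OC)CC[C@@H]1O[Si](C)(C)C(C)(C)C
F3 | step 16 | ring D cyclopentanone (16-oxo, 17-nor) | C[C@]1(C(=O)OC)[C@H]2[C@H](C(=O)OC)[C@@]34C[C@@H](CC[C@H]3[C@]2(C(=O)OC)CC[C@@H]1O[Si](C)(C)C(C)(C)C)C(=O)C4
F4 | step 16 | 16-methylene compound | C[C@]1(C(=O)OC)[C@H]2[C@H](C(=O)OC)[C@@]34C[C@@H](CC[C@H]3[C@]2(C(=O)OC)CC[C@@H]1O[Si](C)(C)C(C)(C)C)C(=C)C4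
F5 | step 7 | C3 dioxolane of 11 | C[C@]1(C(=O)OC)C2=Cc3cc(Cl)ccc3[C@]2(C(=O)OC)CCC14OCCO4
F6 | step 7 | C6 pinacol boronate (H5 β, boron β) | C[C@]1(C(=O)OC)[C@H]2[C@H](B4OC(C)(C)C(C)(C)O4)c3cc(Cl)ccc3[C@]2(C(=O)OC)CCC15OCCO5
F7 | step 7 | ketal alcohol (C7 hydroxymethyl) | C[C@]1(C(=O)OC)[C@H]2[C@H](CO)c3cc(Cl)ccc3[C@]2(C(=O)OC)CCC14OCCO4
F8 | step 7 | keto alcohol | C[C@]1(C(=O)OC)[C@H]2[C@H](CO)c3cc(Cl)ccc3[C@]2(C(=O)OC)CCC1=O
F9 | step 12 | C7 acid of the 13-acetyl arene | C[C@]1(C(=O)OC)[C@H]2[C@H](C(=O)O)c3cc(C(C)=O)ccc3[C@]2(C(=O)OC)CC[C@@H]1O[Si](C)(C)C(C)(C)C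
F10 | step 12 | C7 methyl ester of the 13-acetyl arene | C[C@]1(C(=O)OC)[C@H]2[C@H](C(=O)OC)c3cc(C(C)=O)ccc3[C@]2(C(=O)OC)CC[C@@H]1O[Si](C)(C)C(C)(C)C
F11 | step 12 | 6-epi ester (C7 α) | C[C@]1(C(=O)OC)[C@H]2[C@@H](C(=O)OC)c3cc(C(C)=O)ccc3[C@]2(C(=O)OC)CC[C@@H]1O[Si](C)(C)C(C)(C)C
F12 | step 12 | perhydro 6-epi carbinol (H8, H9, H13 β) | C[C@]1(C(=O)OC)[C@H]2[C@@H](C(=O)OC)[C@H]3C[C@@H](C(C)O)CC[C@H]3[C@]2(C(=O)OC)CC[C@@H]1O[Si](C)(C)C(C)(C)C
F13 | step 12 | 6,13-bis-epi keto triester | C[C@]1(C(=O)OC)[C@H]2[C@@H](C(=O)OC)[C@H]3C[C@@H](C(C)=O)CC[C@H]3[C@]2(C(=O)OC)CC[C@@H]1O[Si](C)(C)C(C)(C)C
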